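## Retrosynthetic overview

1. The target comes from C2-selective acetylation of the 2,3-diol, which comes from hydrolysis of its trans-fused 2,3-acetonide.
2. Rings A and B are closed in one operation, ring A first and then ring B, from an acyclic (E,E)-triene with a terminal isopropenyl group. A light-driven cobalt-hydride radical bicycloisomerization forms C4–C5 and C9–C10 and leaves the 7-ene.
3. The triene comes from a B-alkyl Suzuki coupling (C5–C6) of an (E)-vinyl iodide with the 9-BBN adduct of a C11 diene.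
4. The vinyl iodide comes from Negishi carboalumination of a propargyl isopropenyl dioxolane made from dimethyl 2,3-O-isopropylidene-L-tartrate. The tartrate supplies C2 and C3; its ester carbons become C1 and C4.
5. The diene comes from SeO2 oxidation and methylenation of (S)-citronellyl acetate, which supplies C13 and the C15 acetate.

Assumption: the target is read from the SMILES as the ent-labdane (2S,3S,5S,9R,10S,13S)-2-acetoxy-3-hydroxylabd-7-en-15-yl acetate; labdane numbering is used throughout.

## Route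

Step 1
Reactants: 1 dimethyl (4R,5R)-2,2-dimethyl-1,3-dioxolane-4,5-dicarboxylate (dimethyl 2,3-O-isopropylidene-L-tartrate)
Product: 2 methyl (4R,5S)-5-(hydroxymethyl)-2,2-dimethyl-1,3-dioxolane-4-carboxylate
Conditions: NaBH4 (0.6 equiv), MeOH, 0 °C to rt
Reagents that add atoms: none
Why: Hydride mono-reduction of a C2-symmetric diester, where both esters are equivalent so only conversion must be controlled (diester and diol are separated and recycled); no stereocenter is touched.

Step 2
Reactants: 2 methyl (4R,5S)-5-(hydroxymethyl)-2,2-dimethyl-1,3-dioxolane-4-carboxylate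
Product: 3 2-[(4R,5S)-5-(hydroxymethyl)-2,2-dimethyl-1,3-dioxolan-4-yl]propan-2-ol
Conditions: MeMgBr (4 equiv), THF, 0 °C to rt
Reagents that add atoms: methylmagnesium bromide, C[Mg]Br
Why: Double Grignard addition to the ester builds the tertiary carbinol that becomes C4 with C18 and C19; the α-stereocenter sits in the thermodynamically preferred trans-dioxolane, so it is not at risk.

Step 3
Reactants: 3 2-[(4R,5S)-5-(hydroxymethyl)-2,2-dimethyl-1,3-dioxolan-4-yl]propan-2-ol
Product: 5 2-[(4R,5S)-2,2-dimethyl-5-(prop-2-yn-1-yl)-1,3-dioxolan-4-yl]propan-2-ol, via primary triflate 4 (not isolated)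
Conditions: Tf2O (1.05 equiv), 2,6-lutidine, CH2Cl2, −78 °C; then LiC≡CH (from acetylene and n-BuLi, 3.5 equiv), THF/DMPU, −78 to −20 °C
Reagents that add atoms: lithium acetylide, [Li]C#C
Why: Chemoselective triflation of the primary hydroxyl followed by SN2 alkynylation of the dioxolanylmethyl triflate adds C10 and C5; ring closure by the tertiary alkoxide would need a trans-fused bicyclo[3.3.0] ether and should not compete.

Step 4
Reactants: 5 2-[(4R,5S)-2,2-dimethyl-5-(prop-2-yn-1-yl)-1,3-dioxolan-4-yl]propan-2-ol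
Product: 6 (4S,5S)-2,2-dimethyl-4-(prop-1-en-2-yl)-5-(prop-2-yn-1-yl)-1,3-dioxolane
Conditions: SOCl2, pyridine, CH2Cl2, −20 to 0 °C
Reagents that add atoms: none
Why: E2 dehydration of the tertiary chlorosulfite removes one of six unhindered methyl hydrogens in preference to the single shielded α-oxy methine hydrogen, as in terpene 2-hydroxyprop-2-yl dehydrations, giving the isopropenyl group with C3 untouched.

Step 5
Reactants: 6 (4S,5S)-2,2-dimethyl-4-(prop-1-en-2-yl)-5-(prop-2-yn-1-yl)-1,3-dioxolane
Product: 8 (4S,5S)-4-[(2E)-3-iodo-2-methylprop-2-en-1-yl]-2,2-dimethyl-5-(prop-1-en-2-yl)-1,3-dioxolane, via alkenylalane 7 (not isolated)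
Conditions: Me3Al (2.5 equiv), Cp2ZrCl2 (0.25 equiv), H2O (1 equiv), CH2Cl2, −23 °C; then I2, THF, −30 °C
Reagents that add atoms: trimethylaluminium, C[Al](C)C; iodine, II
Why: Negishi zirconium-catalysed syn-carboalumination of the terminal alkyne (water-accelerated, fast at low temperature so the acetonide survives) puts the C20 methyl on C10 and aluminium on C5, and iodinolysis with retention gives the (E)-iodide.

Step 6
Reactants: 9 (S)-citronellol, (3S)-3,7-dimethyloct-6-en-1-ol
Product: 10 (3S)-3,7-dimethyloct-6-en-1-yl acetate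
Conditions: Ac2O, pyridine, DMAP (cat.), CH2Cl2, 0 °C to rt
Reagents that add atoms: acetic anhydride, CC(=O)OC(C)=O
Why: Standard acylation installs the C15 acetate of the target at the start, where it also protects the alcohol; C13 is bought in.

Step 7
Reactants: 10 (3S)-3,7-dimethyloct-6-en-1-yl acetate
Product: 12 (3S,6E)-3,7-dimethyl-8-oxooct-6-en-1-yl acetate, via allylic alcohol 11 (not isolated)
Conditions: SeO2 (0.3 equiv), t-BuOOH, salicylic acid (cat.), CH2Cl2, rt; then MnO2, CH2Cl2, rt
Reagents that add atoms: tert-butyl hydroperoxide, CC(C)(C)OO; selenium dioxide, O=[Se]=O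
Why: Riley allylic oxidation (ene reaction then [2,3]-shift) is selective for the (E)-methyl group of the trisubstituted olefin, and MnO2 takes the crude allylic alcohol/enal mixture to the (E)-enal without touching the acetate.

Step 8
Reactants: 12 (3S,6E)-3,7-dimethyl-8-oxooct-6-en-1-yl acetate
Product: 13 (3S,6E)-3,7-dimethylnona-6,8-dien-1-yl acetate
Conditions: Ph3PCH3Br, KN(SiMe3)2 (1.1 equiv of ylide), THF, −78 to 0 °C
Reagents that add atoms: methyltriphenylphosphonium bromide, C[P+](c1ccccc1)(c1ccccc1)c1ccccc1.[Br-]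
Why: Wittig methylenation of the enal is much faster than attack on the acetate and adds C6 without disturbing the (E)-olefin.

Step 9
Reactants: 13 (3S,6E)-3,7-dimethylnona-6,8-dien-1-yl acetate; 8 (4S,5S)-4-[(2E)-3-iodo-2-methylprop-2-en-1-yl]-2,2-dimethyl-5-(prop-1-en-2-yl)-1,3-dioxolane
Product: 15 (3S,6E,10E)-12-[(4S,5S)-2,2-dimethyl-5-(prop-1-en-2-yl)-1,3-dioxolan-4-yl]-3,7,11-trimethyldodeca-6,10-dien-1-yl acetate, via alkylborane 14 (not isolated)
Conditions: 9-BBN (1.1 equiv), THF, 0 °C to rt; then 8, PdCl2(dppf) (dppf = 1,1′-bis(diphenylphosphino)ferrocene, 5 mol%), AsPh3, Cs2CO3, DMF/H2O, rt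
Reagents that add atoms: none
Why: 9-BBN hydroborates only the terminal vinyl group of the diene (boron on C6), and the B-alkyl Suzuki–Miyaura coupling forms C5–C6 with retention of the (E)-iodide geometry under conditions mild enough for the acetate.

Step 10
Reactants: 15 (3S,6E,10E)-12-[(4S,5S)-2,2-dimethyl-5-(prop-1-en-2-yl)-1,3-dioxolan-4-yl]-3,7,11-trimethyldodeca-6,10-dien-1-yl acetate
Product: 16 (2S,3S,5S,9R,10S,13S)-2,3-(isopropylidenedioxy)labd-7-en-15-yl acetate
Conditions: [N,N′-bis(3,5-di-tert-butylsalicylidene)ethane-1,2-diaminato]cobalt (divalent cobalt, achiral ligand, 1 mol%), 4CzIPN (2 mol%), 2,4,6-collidinium triflate (10 mol%), i-Pr2NEt (5 mol%), degassed PhCF3/acetone, 5 mM, 450 nm LEDs, 25 °C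
Reagents that add atoms: none
Why: Proposed new method: a light-driven cobalt-hydride (MHAT) radical bicycloisomerization in which photoreduced 4CzIPN and collidinium turn the divalent cobalt salen into a trivalent cobalt hydride that gives H• only to the 1,1-disubstituted isopropenyl group; the β-oxygenated tertiary C4 radical closes 6-endo on C5 and the C10 radical 6-endo on C9 through a chair–chair transition state in which the trans-fused acetonide forces O2 and O3 equatorial, so the tartrate-derived C2/C3 set C5, C10 and C9 (trans-decalin, axial C20 methyl, equatorial side chain from the E-olefin); divalent cobalt then takes H• back from the C8 radical, and any 8(17)-exocyclic isomer re-enters the cycle until only the hydride-inert trisubstituted 7-ene remains; the closest known chemistry is the thermal cobalt-salen/silane MHAT cycloisomerization and one-position isomerization of alkenes, photochemical cobalt-hydride hydrofunctionalization, and the Cp2TiCl (trivalent titanium) radical bicyclization of epoxypolyenes, which runs through the same β-oxy tertiary radical.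

Step 11
Reactants: 16 (2S,3S,5S,9R,10S,13S)-2,3-(isopropylidenedioxy)labd-7-en-15-yl acetate
Product: 17 (2S,3S,5S,9R,10S,13S)-2,3-dihydroxylabd-7-en-15-yl acetate
Conditions: AcOH/THF/H2O (3:1:1), 45 °C
Reagents that add atoms: none
Why: Acid-catalysed acetal hydrolysis of the strained trans-fused acetonide is easy, and the primary acetate and trisubstituted olefin are stable to aqueous acetic acid.

Step 12
Reactants: 17 (2S,3S,5S,9R,10S,13S)-2,3-dihydroxylabd-7-en-15-yl acetate
Product: 18 (2S,3S,5S,9R,10S,13S)-2-acetoxy-3-hydroxylabd-7-en-15-yl acetate (CNP0144124.2)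
Conditions: AcCl (1.05 equiv), 2,4,6-collidine, CH2Cl2, −78 to −40 °C
Reagents that add atoms: acetyl chloride, CC(=O)Cl
Why: Kinetic regioselective acylation favours the equatorial C2 hydroxyl over the equatorial C3 hydroxyl, which is neopentyl and flanked by the C4 gem-dimethyl group.

## Compound list

1 | dimethyl (4R,5R)-2,2-dimethyl-1,3-dioxolane-4,5-dicarboxylate | COC(=O)[C@@H]1OC(C)(C)O[C@H]1C(=O)OC | starting material
2 | methyl (4R,5S)-5-(hydroxymethyl)-2,2-dimethyl-1,3-dioxolane-4-carboxylate | COC(=O)[C@@H]1OC(C)(C)O[C@H]1CO | intermediate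
3 | 2-[(4R,5S)-5-(hydroxymethyl)-2,2-dimethyl-1,3-dioxolan-4-yl]propan-2-ol | CC(C)(O)[C@@H]1OC(C)(C)O[C@H]1CO | intermediate
4 | [(4S,5R)-5-(2-hydroxypropan-2-yl)-2,2-dimethyl-1,3-dioxolan-4-yl]methyl trifluoromethanesulfonate | CC(C)(O)[C@@H]1OC(C)(C)O[C@H]1COS(=O)(=O)C(F)(F)F | intermediate
5 | 2-[(4R,5S)-2,2-dimethyl-5-(prop-2-yn-1-yl)-1,3-dioxolan-4-yl]propan-2-ol | CC(C)(O)[C@@H]1OC(C)(C)O[C@H]1CC#C | intermediate
6 | (4S,5S)-2,2-dimethyl-4-(prop-1-en-2-yl)-5-(prop-2-yn-1-yl)-1,3-dioxolane | CC(=C)[C@@H]1OC(C)(C)O[C@H]1CC#C | intermediate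
7 | dimethyl{(1E)-3-[(4S,5S)-2,2-dimethyl-5-(prop-1-en-2-yl)-1,3-dioxolan-4-yl]-2-methylprop-1-en-1-yl}alumane | CC(=C)[C@@H]1OC(C)(C)O[C@H]1C/C(C)=C/[Al](C)C | intermediate
8 | (4S,5S)-4-[(2E)-3-iodo-2-methylprop-2-en-1-yl]-2,2-dimethyl-5-(prop-1-en-2-yl)-1,3-dioxolane | CC(=C)[C@@H]1OC(C)(C)O[C@H]1C/C(C)=C/I | intermediate
9 | (S)-citronellol, (3S)-3,7-dimethyloct-6-en-1-ol | OCC[C@@H](C)CCC=C(C)C | starting material
10 | (3S)-3,7-dimethyloct-6-en-1-yl acetate | CC(=O)OCC[C@@H](C)CCC=C(C)C | intermediate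
11 | (3S,6E)-8-hydroxy-3,7-dimethyloct-6-en-1-yl acetate | CC(=O)OCC[C@@H](C)CC/C=C(\C)CO | intermediate
12 | (3S,6E)-3,7-dimethyl-8-oxooct-6-en-1-yl acetate | CC(=O)OCC[C@@H](C)CC/C=C(\C)C=O | intermediate
13 | (3S,6E)-3,7-dimethylnona-6,8-dien-1-yl acetate | CC(=O)OCC[C@@H](C)CC/C=C(\C)C=C | intermediate
14 | (3S,6E)-9-(9-borabicyclo[3.3.1]nonan-9-yl)-3,7-dimethylnon-6-en-1-yl acetate | CC(=O)OCC[C@@H](C)CC/C=C(\C)CCB1C2CCCC1CCC2 | intermediate
15 | (3S,6E,10E)-12-[(4S,5S)-2,2-dimethyl-5-(prop-1-en-2-yl)-1,3-dioxolan-4-yl]-3,7,11-trimethyldodeca-6,10-dien-1-yl acetate | CC(=O)OCC[C@@H](C)CC/C=C(\C)CC/C=C(\C)C[C@@H]1OC(C)(C)O[C@H]1C(C)=C | intermediate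
16 | (2S,3S,5S,9R,10S,13S)-2,3-(isopropylidenedioxy)labd-7-en-15-yl acetate (trans-fused 2,3-acetonide of 17) | CC(=O)OCC[C@@H](C)CC[C@@H]1C(C)=CC[C@@H]2C(C)(C)[C@@H]3OC(C)(C)O[C@H]3C[C@@]12C | intermediate
17 | (2S,3S,5S,9R,10S,13S)-2,3-dihydroxylabd-7-en-15-yl acetate | CC(=O)OCC[C@@H](C)CC[C@@H]1C(C)=CC[C@@H]2C(C)(C)[C@H](O)[C@@H](O)C[C@@]12C | intermediate
18 | (2S,3S,5S,9R,10S,13S)-2-acetoxy-3-hydroxylabd-7-en-15-yl acetate (CNP0144124.2) | CC(=O)OCC[C@@H](C)CC[C@@H]1C(C)=CC[C@@H]2C(C)(C)[C@H](O)[C@@H](OC(C)=O)C[C@@]12C | target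

## Step count and risks

Total steps: 12. Longest linear sequence: 9 (steps 1–5 and 9–12, from compound 1).

**Step 10 (the new bicycloisomerization).**
- The C4 or C10 radical may return H• to divalent cobalt before it cyclizes, giving monocyclic olefins or the C3=C4 enol ether.
- The trans-fused acetonide may slow closure of ring A.
- Some 8(17)- or 8-ene may persist.

The fallback uses known chemistry and sets out from 15. The published thermal, oxidative MHAT radical–polar crossover polyene cyclization is applied: the same achiral cobalt salen (divalent cobalt, 5 mol%), N-fluoro-2,4,6-trimethylpyridinium triflate and PhSiH3 in HFIP/PhCF3 at 0 °C. Here the alkylcobalt is oxidized and the rings close in the cationic manifold with E1-type termination. This gives 16 together with its exocyclic isomer (2S,3S,5S,9R,10S,13S)-2,3-(isopropylidenedioxy)labd-8(17)-en-15-yl acetate F1. F1 is then moved into the ring by the known one-position MHAT olefin isomerization with chlorido[N,N′-bis(3,5-di-tert-butylsalicylidene)ethane-1,2-diaminato]cobalt (trivalent cobalt, 2 mol%) and catalytic PhSiH3 in benzene. The fallback comes back to the route at 16.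

**Step 4 (regiochemistry of the dehydration).**
- The enol ether may form by loss of the C3 hydrogen.
- Hydride shift may occur if the reaction drifts toward E1.

The fallback sets out from 2 and avoids any elimination by building the isopropenyl group through a ketone:
- Amidation of 2 with MeNH(OMe)·HCl/i-PrMgCl gives the Weinreb amide (4R,5S)-5-(hydroxymethyl)-N-methoxy-N,2,2-trimethyl-1,3-dioxolane-4-carboxamide F2.
- MeMgBr converts it into the methyl ketone 1-[(4R,5S)-5-(hydroxymethyl)-2,2-dimethyl-1,3-dioxolan-4-yl]ethan-1-one F3.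
- Wittig methylenation with Ph3P=CH2 (2.2 equiv) gives [(4S,5S)-2,2-dimethyl-5-(prop-1-en-2-yl)-1,3-dioxolan-4-yl]methanol F4; epimerization is harmless because trans is the stable isomer.
- Tf2O/2,6-lutidine gives [(4S,5S)-2,2-dimethyl-5-(prop-1-en-2-yl)-1,3-dioxolan-4-yl]methyl trifluoromethanesulfonate F5, which is treated in the same flask with LiC≡CH in THF/DMPU.

The fallback comes back to the route at 6. It is one step longer and also removes the free tertiary alcohol from the alkynylation.

**Step 12 (C2 versus C3 acetylation).** The 3-acetate and the 2,3-diacetate are the likely by-products. The fallback sets out from 17 and replaces kinetic discrimination by tin-acetal activation. Bu2SnO in toluene at reflux with removal of water gives the 2,3-O-dibutylstannylene acetal of 17, (2S,3S,5S,9R,10S,13S)-2,3-[(dibutylstannanediyl)dioxy]labd-7-en-15-yl acetate F6. AcCl at 0 °C then acylates the less hindered tin-bound O2. The fallback comes back to the route at 18.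

Further compounds
F1 | step 10 | (2S,3S,5S,9R,10S,13S)-2,3-(isopropylidenedioxy)labd-8(17)-en-15-yl acetate | CC(=O)OCC[C@@H](C)CC[C@@H]1C(=C)CC[C@@H]2C(C)(C)[C@@H]3OC(C)(C)O[C@H]3C[C@@]12C
F2 | step 4 | (4R,5S)-5-(hydroxymethyl)-N-methoxy-N,2,2-trimethyl-1,3-dioxolane-4-carboxamide | CON(C)C(=O)[C@@H]1OC(C)(C)O[C@H]1CO
F3 | step 4 | 1-[(4R,5S)-5-(hydroxymethyl)-2,2-dimethyl-1,3-dioxolan-4-yl]ethan-1-one | CC(=O)[C@@H]1OC(C)(C)O[C@H]1CO
F4 | step 4 | [(4S,5S)-2,2-dimethyl-5-(prop-1-en-2-yl)-1,3-dioxolan-4-yl]methanol | CC(=C)[C@@H]1OC(C)(C)O[C@H]1CO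
F5 | step 4 | [(4S,5S)-2,2-dimethyl-5-(prop-1-en-2-yl)-1,3-dioxolan-4-yl]methyl trifluoromethanesulfonate | CC(=C)[C@@H]1OC(C)(C)O[C@H]1COS(=O)(=O)C(F)(F)F
F6 | step 12 | (2S,3S,5S,9R,10S,13S)-2,3-[(dibutylstannanediyl)dioxy]labd-7-en-15-yl acetate | CC(=O)OCC[C@@H](C)CC[C@@H]1C(C)=CC[C@@H]2C(C)(C)[C@@H]3O[Sn](CCCC)(CCCC)O[C@H]3C[C@@]12C
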